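Target: the all-trans (2R,3R,4R)-oxolane made up of O1, C2 (ring A = 4-hydroxy-3-methoxyphenyl), C3 (CH3), C4 (C7′H2–ring B = 4-hydroxy-3,5-dimethoxyphenyl) and C5H2.
Enabling feature: C7′ sits on C4, and C4 reaches O1 through an unsubstituted C5. C7′ can therefore begin as a benzyl ether on O1, and C4/C5 as a terminal alkyne.
Retrosynthetic cuts: C4–H and C5–H (back to the C4=C5 enol ether), then O1–C5 together with C4–C7′, then C2–C3.
Forward order: C2–C3 forms by allenylzinc addition to O-tosylvanillin and O1 is benzylated with a ring B imidate. The only ring then closes while the benzyl group moves from O1 to C4, and hydration, lactol reduction and two deprotections finish the route.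
Stereochemistry: C3 comes from (S)-but-3-yn-2-ol by chirality transfer, C2 from the anti-selective addition, and C4 from thermodynamic epimerisation at the C5 lactol.

Key step: step 8

Remark: the atom labels O1, C2–C5 and C7′ of the target are used for every intermediate. The lactols are handled as C5 anomer mixtures, which is harmless because C5 ends as CH2.
Remark: ring A is carried as its tosylate. This group withdraws strongly, cannot migrate, and is inert to bases, hydrides and Lewis acids. Ring B is carried as its para benzyl ether, which acts as a donor.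

Step 1
Reactants: 1 vanillin
Product: 2 4-formyl-2-methoxyphenyl 4-methylbenzenesulfonate (O-tosylvanillin)
Conditions: TsCl, Et3N, DMAP (cat.), CH2Cl2, 0 °C to rt
Reagents that add atoms: 4-toluenesulfonyl chloride, Cc1ccc(cc1)S(=O)(=O)Cl
Why: Base-mediated O-sulfonylation of a phenol should proceed cleanly, and the tosylate is chosen because it drains electron density from ring A more strongly than an acyl group, cannot be transferred to alkoxides and tolerates every reagent used before step 11.

Step 2
Reactants: 3 (S)-but-3-yn-2-ol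
Product: 4 (S)-but-3-yn-2-yl methanesulfonate
Conditions: MsCl, Et3N, CH2Cl2, −78 to 0 °C
Reagents that add atoms: methanesulfonyl chloride, CS(=O)(=O)Cl
Why: Mesylation of a secondary alcohol takes place at oxygen, so the C–O bond and the (S) configuration stay intact.

Step 3
Reactants: 2 O-tosylvanillin; 4 (S)-but-3-yn-2-yl methanesulfonate
Product: 6 4-[(1R,2R)-1-hydroxy-2-methylbut-3-yn-1-yl]-2-methoxyphenyl 4-methylbenzenesulfonate (anti alcohol), via (aR)-buta-1,2-dien-1-yl(ethyl)zinc 5 (not isolated)
Conditions: Pd(OAc)2 (5 mol %), PPh3 (5 mol %), Et2Zn (3 equiv), THF, −78 to −20 °C; 1 M HCl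
Reagents that add atoms: none
Why: Marshall allenylzinc addition: zerovalent palladium formed in situ displaces the mesylate in an anti SN2′ sense, Et2Zn transmetallates with retention to 5, and a cyclic SE2′ transition state that keeps ring A away from the allenyl methyl group should give the anti alcohol, so that C3 (R) stems from the carbinol centre of 4 by overall inversion and C2 (R) from the transition-state geometry.

Step 4
Reactants: 7 syringaldehyde
Product: 8 4-(benzyloxy)-3,5-dimethoxybenzaldehyde
Conditions: BnBr, K2CO3, DMF, 60 °C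
Reagents that add atoms: benzyl bromide, BrCc1ccccc1
Why: Williamson etherification of the hindered but acidic syringyl phenol with a reactive benzylic halide is routine, and the para alkoxy group it installs is the donor that later stabilises the migrating C7′ cation.

Step 5
Reactants: 8 4-(benzyloxy)-3,5-dimethoxybenzaldehyde
Product: 9 [4-(benzyloxy)-3,5-dimethoxyphenyl]methanol
Conditions: NaBH4, MeOH, 0 °C
Reagents that add atoms: none
Why: Borohydride reduction of an aromatic aldehyde to the benzylic alcohol leaves both the methyl and the benzyl aryl ethers untouched.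

Step 6
Reactants: 9 [4-(benzyloxy)-3,5-dimethoxyphenyl]methanol
Product: 10 4-(benzyloxy)-3,5-dimethoxybenzyl 2,2,2-trichloroacetimidate
Conditions: Cl3CCN, DBU (10 mol %), CH2Cl2, 0 °C
Reagents that add atoms: trichloroacetonitrile, N#CC(Cl)(Cl)Cl
Why: Base-catalysed addition of an alcohol to trichloroacetonitrile (imidate formation as used for 4-methoxybenzyl transfer reagents) should give the acid-labile benzyl donor by simple addition.

Step 7
Reactants: 6 anti alcohol; 10 ring B trichloroacetimidate
Product: 11 4-[(1R,2R)-1-{[4-(benzyloxy)-3,5-dimethoxybenzyl]oxy}-2-methylbut-3-yn-1-yl]-2-methoxyphenyl 4-methylbenzenesulfonate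
Conditions: CSA (10 mol %), CH2Cl2, 0 °C to rt
Reagents that add atoms: none
Why: Acid-catalysed trichloroacetimidate benzylation transfers the electron-rich ring B benzyl group to the hydroxyl oxygen without exposing the propargylic C3–H to strong base, and C2 keeps its configuration because only the O–H bond of 6 is broken.

Step 8
Reactants: 11 homopropargylic ring B benzyl ether
Product: 12 4-[(2R,3R)-4-[4-(benzyloxy)-3,5-dimethoxybenzyl]-3-methyl-2,3-dihydrofuran-2-yl]-2-methoxyphenyl 4-methylbenzenesulfonate
Conditions: Ph3PAuNTf2 (5 mol %), 2,6-di-tert-butylpyridine (10 mol %), 4 Å MS, CH2Cl2 (0.01 M), 0 °C to rt; Et3N quench, basic alumina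
Reagents that add atoms: none
Why: Proposed new method: the cationic monovalent gold fragment Ph3PAu+ binds the terminal alkyne and the ether oxygen O1 adds anti to gold at the terminal carbon C5 in a 5-endo-dig closure (the 4-exo alternative is too strained), which gives a cyclic oxonium ion with gold on C4. The O1–C7′ bond then ionises to a contact ion pair of the 4-benzyloxy-3,5-dimethoxybenzyl cation and a 4-aurated 2,3-dihydrofuran, whose C4 is doubly activated as enol ether β-carbon and vinylgold carbon and should capture the cation (C4–C7′) with release of the catalyst, so that no atom is lost. The closest known reaction types are the PtCl2- and gold-catalysed carboalkoxylations of 2-alkynylphenyl benzyl or allyl ethers to 3-substituted benzofurans and the gold-catalysed 5-endo-dig cycloisomerisation of homopropargylic alcohols, and joining the two on an aliphatic ether is untested. No stereocentre is created, and C2 and C3 persist because none of their bonds is meant to break. The selectivity needed is heterolysis of O1–C7′ and not of O1–C2, which the para alkoxy donor of ring B secures against the sulfonate-deactivated ring A, and the same deactivation makes ring A a poor partner for a competing 6-endo hydroarylation. High dilution, sieves and the hindered pyridine are there to suppress crossover of the cation, hydration and protodeauration.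

Step 9
Reactants: 12 4-benzyl-2,3-dihydrofuran
Product: 14 4-[(2R,3R,4R)-4-[4-(benzyloxy)-3,5-dimethoxybenzyl]-5-hydroxy-3-methyloxolan-2-yl]-2-methoxyphenyl 4-methylbenzenesulfonate (all-trans lactol; both C5 anomers), via C4-epimeric lactol mixture 13 (not isolated)
Conditions: TsOH·H2O (5 mol %), THF–H2O 9:1, rt; aq NaHCO3; crude, DBU (0.3 equiv), CH2Cl2, rt
Reagents that add atoms: water, O
Why: Acid-catalysed enol ether hydration (protonation at C4, water capture at C5) gives 13 without facial control at C4, and DBU then epimerises C4 through the enolate of the ring-opened γ-hydroxy aldehyde (thermodynamic α-epimerisation), which should funnel the material into the all-trans lactol with the C4 benzyl group anti to the C3 methyl group.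

Step 10
Reactants: 14 all-trans lactol
Product: 15 4-[(2R,3R,4R)-4-[4-(benzyloxy)-3,5-dimethoxybenzyl]-3-methyloxolan-2-yl]-2-methoxyphenyl 4-methylbenzenesulfonate
Conditions: Et3SiH, BF3·OEt2, CH2Cl2, −78 to −40 °C
Reagents that add atoms: none
Why: Ionic reduction of a lactol (Kursanov–Parnes type): BF3 ionises C5–OH, Et3SiH should quench the oxocarbenium ion faster than C4 can lose its proton at low temperature, and the tosylated ring A keeps O1–C2 from ionising and cyclising onto ring B, so all three stereocentres are retained.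

Step 11
Reactants: 15 oxolane tosylate
Product: 16 4-[(2R,3R,4R)-4-[4-(benzyloxy)-3,5-dimethoxybenzyl]-3-methyloxolan-2-yl]-2-methoxyphenol
Conditions: Mg, MeOH, rt; 1 M HCl
Reagents that add atoms: none
Why: Magnesium in methanol cleaves aryl sulfonates by single-electron transfer into the S–O bond, a mild reductive desulfonylation that leaves the methyl ethers, the benzyl ether and the oxolane untouched.

Step 12
Reactants: 16 ring B benzyl ether
Product: 17 4-{[(3R,4R,5R)-5-(4-hydroxy-3-methoxyphenyl)-4-methyloxolan-3-yl]methyl}-2,6-dimethoxyphenol (target; 2R,3R,4R in the numbering used here)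
Conditions: H2 (1 atm), 10% Pd/C, EtOAc, rt
Reagents that add atoms: none
Why: Catalytic hydrogenolysis removes the phenolic benzyl ether much faster than it attacks the cyclic secondary benzylic C2–O1 bond, so stopping after one equivalent of hydrogen in a neutral solvent should deliver the target with its three centres intact.

Compound list
1 | vanillin | COc1cc(C=O)ccc1O | starting material
2 | 4-formyl-2-methoxyphenyl 4-methylbenzenesulfonate | COc1cc(C=O)ccc1OS(=O)(=O)c1ccc(C)cc1 | intermediate
3 | (S)-but-3-yn-2-ol | C[C@H](O)C#C | starting material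
4 | (S)-but-3-yn-2-yl methanesulfonate | C[C@H](OS(C)(=O)=O)C#C | intermediate
5 | (aR)-buta-1,2-dien-1-yl(ethyl)zinc | CC([H])=[C@]=C([H])[Zn]CC | intermediate
6 | 4-[(1R,2R)-1-hydroxy-2-methylbut-3-yn-1-yl]-2-methoxyphenyl 4-methylbenzenesulfonate | COc1cc([C@H](O)[C@H](C)C#C)ccc1OS(=O)(=O)c1ccc(C)cc1 | intermediate
7 | syringaldehyde | COc1cc(C=O)cc(OC)c1O | starting material
8 | 4-(benzyloxy)-3,5-dimethoxybenzaldehyde | COc1cc(C=O)cc(OC)c1OCc1ccccc1 | intermediate
9 | [4-(benzyloxy)-3,5-dimethoxyphenyl]methanol | COc1cc(CO)cc(OC)c1OCc1ccccc1 | intermediate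
10 | 4-(benzyloxy)-3,5-dimethoxybenzyl 2,2,2-trichloroacetimidate | COc1cc(COC(=N)C(Cl)(Cl)Cl)cc(OC)c1OCc1ccccc1 | intermediate
11 | 4-[(1R,2R)-1-{[4-(benzyloxy)-3,5-dimethoxybenzyl]oxy}-2-methylbut-3-yn-1-yl]-2-methoxyphenyl 4-methylbenzenesulfonate | COc1cc([C@H](OCc2cc(OC)c(OCc3ccccc3)c(OC)c2)[C@H](C)C#C)ccc1OS(=O)(=O)c1ccc(C)cc1 | intermediate
12 | 4-[(2R,3R)-4-[4-(benzyloxy)-3,5-dimethoxybenzyl]-3-methyl-2,3-dihydrofuran-2-yl]-2-methoxyphenyl 4-methylbenzenesulfonate | COc1cc([C@@H]2OC=C(Cc3cc(OC)c(OCc4ccccc4)c(OC)c3)[C@H]2C)ccc1OS(=O)(=O)c1ccc(C)cc1 | intermediate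
13 | 4-[(2R,3R)-4-[4-(benzyloxy)-3,5-dimethoxybenzyl]-5-hydroxy-3-methyloxolan-2-yl]-2-methoxyphenyl 4-methylbenzenesulfonate, epimers at C4 and C5 | COc1cc([C@@H]2OC(O)C(Cc3cc(OC)c(OCc4ccccc4)c(OC)c3)[C@H]2C)ccc1OS(=O)(=O)c1ccc(C)cc1 | intermediate
14 | 4-[(2R,3R,4R)-4-[4-(benzyloxy)-3,5-dimethoxybenzyl]-5-hydroxy-3-methyloxolan-2-yl]-2-methoxyphenyl 4-methylbenzenesulfonate, both C5 anomers | COc1cc([C@@H]2OC(O)[C@H](Cc3cc(OC)c(OCc4ccccc4)c(OC)c3)[C@H]2C)ccc1OS(=O)(=O)c1ccc(C)cc1 | intermediate
15 | 4-[(2R,3R,4R)-4-[4-(benzyloxy)-3,5-dimethoxybenzyl]-3-methyloxolan-2-yl]-2-methoxyphenyl 4-methylbenzenesulfonate | COc1cc([C@@H]2OC[C@H](Cc3cc(OC)c(OCc4ccccc4)c(OC)c3)[C@H]2C)ccc1OS(=O)(=O)c1ccc(C)cc1 | intermediate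
16 | 4-[(2R,3R,4R)-4-[4-(benzyloxy)-3,5-dimethoxybenzyl]-3-methyloxolan-2-yl]-2-methoxyphenol | COc1cc([C@@H]2OC[C@H](Cc3cc(OC)c(OCc4ccccc4)c(OC)c3)[C@H]2C)ccc1O | intermediate
17 | 4-{[(3R,4R,5R)-5-(4-hydroxy-3-methoxyphenyl)-4-methyloxolan-3-yl]methyl}-2,6-dimethoxyphenol | COc1cc([C@@H]2OC[C@H](Cc3cc(OC)c(O)c(OC)c3)[C@H]2C)ccc1O | target

Total step count: 12
Longest linear sequence: 9 steps (steps 4 to 12, from syringaldehyde)

Steps most likely to fail

**Risk 1, step 8.** Several processes could divert the reaction:
- 1,5-hydride transfer from C7′H2 to the gold-activated alkyne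
- escape of the benzyl cation from the ion pair into intermolecular Friedel–Crafts alkylation, followed by protodeauration
- hydroarylation of the alkyne by ring A
- ionisation at C2 with loss of configuration

The fallback uses known chemistry only, sets out from 6 and returns at 14. Hydroboration of the terminal alkyne with Cy2BH (in excess, since the free hydroxyl consumes one equivalent) and oxidation with NaBO3·4H2O should give the C4-unsubstituted lactol F1. TEMPO/PhI(OAc)2 oxidises it to the trans-4-methyl-5-aryl γ-lactone F2. 4-(Benzyloxy)-3,5-dimethoxybenzyl bromide F3, made from 9 with PBr3, alkylates the LiN(SiMe3)2 enolate of F2 at −78 °C on the face anti to the C3 methyl group and gives the all-trans α-benzyl lactone F4. Reduction with i-Bu2AlH at −78 °C, to which the tosylate is inert, takes F4 to lactol 14. This path sets C4 kinetically and therefore also bypasses step 9.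

**Risk 2, step 9.** The equilibration at C4 may be slow or only weakly biased at the lactol level. The ring-opened aldehyde may also be consumed by base-induced self-condensation.

The fallback sets out from 13 and returns at 14, and it moves the epimerisation to the lactone oxidation level. TEMPO/PhI(OAc)2 converts the crude mixture into the α-benzyl lactone as C4 epimers F5. DBU in toluene equilibrates the more acidic lactone α-centre, for which the trans α,β arrangement is the established thermodynamic outcome, to the all-trans α-benzyl lactone F4. Reduction with i-Bu2AlH at −78 °C then gives 14.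

**Risk 3, step 3.** The aromatic aldehyde may show only modest anti/syn discrimination in the cyclic transition state. The allenylmetal may also racemise partly before it adds.

The fallback sets out from 2 and returns at 11. Brown crotylboration of 2 with (E)-crotyldiisopinocampheylborane of the (−)-α-pinene series (−78 °C, then NaOH/H2O2) should give the anti homoallylic alcohol F6. Imidate 10 with catalytic CSA converts it into the homoallylic ring B benzyl ether F7. OsO4 (cat.)/NaIO4/2,6-lutidine cleaves the vinyl group to the α-methyl aldehyde F8. The Ohira–Bestmann reagent with K2CO3 in MeOH homologates F8 to alkyne 11.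

Further compounds
F1 | step 8 | 4-[(2R,3R)-5-hydroxy-3-methyloxolan-2-yl]-2-methoxyphenyl 4-methylbenzenesulfonate (C4-unsubstituted lactol) | COc1cc([C@@H]2OC(O)C[C@H]2C)ccc1OS(=O)(=O)c1ccc(C)cc1
F2 | step 8 | 2-methoxy-4-[(2R,3R)-3-methyl-5-oxooxolan-2-yl]phenyl 4-methylbenzenesulfonate (trans-4-methyl-5-aryl γ-lactone) | COc1cc([C@@H]2OC(=O)C[C@H]2C)ccc1OS(=O)(=O)c1ccc(C)cc1
F3 | step 8 | 4-(benzyloxy)-3,5-dimethoxybenzyl bromide | COc1cc(CBr)cc(OC)c1OCc1ccccc1
F4 | step 8 | 4-[(2R,3R,4R)-4-[4-(benzyloxy)-3,5-dimethoxybenzyl]-3-methyl-5-oxooxolan-2-yl]-2-methoxyphenyl 4-methylbenzenesulfonate (all-trans α-benzyl lactone) | COc1cc([C@@H]2OC(=O)[C@H](Cc3cc(OC)c(OCc4ccccc4)c(OC)c3)[C@H]2C)ccc1OS(=O)(=O)c1ccc(C)cc1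
F5 | step 9 | 4-[(2R,3R)-4-[4-(benzyloxy)-3,5-dimethoxybenzyl]-3-methyl-5-oxooxolan-2-yl]-2-methoxyphenyl 4-methylbenzenesulfonate (α-benzyl lactone as C4 epimers) | COc1cc([C@@H]2OC(=O)C(Cc3cc(OC)c(OCc4ccccc4)c(OC)c3)[C@H]2C)ccc1OS(=O)(=O)c1ccc(C)cc1
F6 | step 3 | 4-[(1R,2R)-1-hydroxy-2-methylbut-3-en-1-yl]-2-methoxyphenyl 4-methylbenzenesulfonate (anti homoallylic alcohol) | COc1cc([C@H](O)[C@H](C)C=C)ccc1OS(=O)(=O)c1ccc(C)cc1
F7 | step 3 | 4-[(1R,2R)-1-{[4-(benzyloxy)-3,5-dimethoxybenzyl]oxy}-2-methylbut-3-en-1-yl]-2-methoxyphenyl 4-methylbenzenesulfonate (homoallylic ring B benzyl ether) | COc1cc([C@H](OCc2cc(OC)c(OCc3ccccc3)c(OC)c2)[C@H](C)C=C)ccc1OS(=O)(=O)c1ccc(C)cc1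
F8 | step 3 | 4-[(1R,2S)-1-{[4-(benzyloxy)-3,5-dimethoxybenzyl]oxy}-2-methyl-3-oxopropyl]-2-methoxyphenyl 4-methylbenzenesulfonate (α-methyl aldehyde) | COc1cc([C@H](OCc2cc(OC)c(OCc3ccccc3)c(OC)c2)[C@H](C)C=O)ccc1OS(=O)(=O)c1ccc(C)cc1
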